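Atoms C2, C3 and C4 of the pyran ring, with the 3-isopropyl and 4-isobutyl groups, are the self-aldol enal of isovaleraldehyde; its β-carbon becomes C4 and its carbonyl carbon C2. The route therefore cuts C4–C4a and O1–C2 (ring A) and C2–C1' (ring B). In the key step a chiral primary amine joins this enal to 4-(1,3-dithian-2-yl)-3,5-dimethoxyphenol, a symmetric ring A with masked formyl group: Friedel–Crafts conjugate addition makes C4–C4a and sets C4 (S), hemiacetalisation makes O1–C2 and closes the pyran ring. Dehydration to a 4H-chromene and acid-mediated addition of diformylphloroglucinol (ring B) across C2=C3 then set C3 and C2 under substrate control; demethylation finishes.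

Key step: step 3

Assumption: the sense of induction of the cinchona-derived primary amine on this new substrate pair cannot be predicted safely; whichever pseudoenantiomer leads to the 4S series is taken, as judged from the first run.

Step 1
Reactants: 1 isovaleraldehyde (3-methylbutanal), two molecules
Product: 2 (E)-2-isopropyl-5-methylhex-2-enal
Conditions: NaOH (aq, 10 mol %), 70 °C, then distillation
Reagents that add atoms: none
Why: Base-catalysed self-aldol addition followed by E1cB dehydration (aldol condensation) gives the conjugated enal, whose E isomer (formyl group and β-alkyl chain on opposite sides) is the thermodynamic one.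

Step 2
Reactants: 3 4-hydroxy-2,6-dimethoxybenzaldehyde
Product: 4 4-(1,3-dithian-2-yl)-3,5-dimethoxyphenol
Conditions: HS(CH2)3SH (1.2 equiv), BF3·OEt2 (0.3 equiv), CH2Cl2–AcOH, 0 → 25 °C
Reagents that add atoms: propane-1,3-dithiol, SCCCS
Why: Lewis-acid-catalysed dithioacetalisation (1,3-dithiane formation) of an aryl aldehyde removes the electrophilic, ring-deactivating formyl group before the amine-catalysed step and gives a mask that tolerates acid cocatalysts.

Step 3
Reactants: 2 (E)-2-isopropyl-5-methylhex-2-enal; 4 4-(1,3-dithian-2-yl)-3,5-dimethoxyphenol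
Product: 6 (4S)-6-(1,3-dithian-2-yl)-4-isobutyl-3-isopropyl-5,7-dimethoxychroman-2-ol (C2/C3 epimer mixture), via open-chain hydroxyaryl aldehyde 5 (not isolated)
Conditions: 2 (1.5 equiv), 9-amino-9-deoxy-epi-quinidine or 9-amino-9-deoxy-epi-quinine (20 mol %, whichever delivers the 4S product), CF3CO2H (40 mol %), toluene, 40 °C
Reagents that add atoms: none
Why: Proposed new method: the primary amine and the acid condense with 2 to an iminium ion, an ortho carbon of 4 attacks its β-carbon and rearomatises, the enamine is protonated at C3 and hydrolysed to aldehyde 5, and the phenol oxygen then adds to the formyl carbon. The closest known reaction types are the amine-catalysed Friedel–Crafts alkylation/hemiacetalisation of electron-rich phenols and naphthols with unbranched enals to chroman-2-ols and the primary-amine iminium activation of α-branched enals toward indole-type carbon nucleophiles; their combination on a phenol and an α-branched β-alkyl enal is the new element. The pyran ring is closed by C4–C4a bond formation followed by a 6-exo-trig hemiacetalisation (O1–C2), which also withdraws the product from the reversible amine equilibria. C4 is the only stereocentre that matters and should be fixed as S by the cinchona scaffold, which shields one face of the ion-paired iminium β-carbon, whereas C3 (enamine protonation) and C2 (anomeric) are left uncontrolled on purpose because step 5 removes both. The step needs 1,4- rather than 1,2-addition, C- rather than O-alkylation and a single ring position: the α-isopropyl group blocks the iminium carbon, the soft acceptor and the phloroglucinol-type ring favour C-attack, and in 4 the two ortho carbons are equivalent while the para carbon carries the dithiane.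

Step 4
Reactants: 6 (4S)-6-(1,3-dithian-2-yl)-4-isobutyl-3-isopropyl-5,7-dimethoxychroman-2-ol
Product: 7 (4S)-2-hydroxy-4-isobutyl-3-isopropyl-5,7-dimethoxychroman-6-carbaldehyde (C2/C3 epimer mixture)
Conditions: MeI (10 equiv), CaCO3 (3 equiv), MeCN–H2O 9:1, 40 °C
Reagents that add atoms: water, O
Why: Alkylative dithiane hydrolysis: S-methylation turns sulfur into a leaving group and water captures the thionium ion stabilised by the trioxygenated ring, while the non-oxidative medium, kept near neutral by insoluble CaCO3, should spare the hemiacetal, the electron-rich ring and C4 and should not methylate the ring-opened phenol.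

Step 5
Reactants: 7 (4S)-2-hydroxy-4-isobutyl-3-isopropyl-5,7-dimethoxychroman-6-carbaldehyde
Product: 8 (4S)-4-isobutyl-3-isopropyl-5,7-dimethoxy-4H-chromene-6-carbaldehyde
Conditions: p-TsOH·H2O (5 mol %), toluene, 4 Å MS, 80 °C
Reagents that add atoms: none
Why: Acid-catalysed dehydration of a cyclic hemiacetal to its enol ether (chroman-2-ol to 4H-chromene) with removal of water makes all C2/C3 isomers converge on one compound without touching C4, and acid is preferred to a sulfonyl chloride/amine protocol because base would open the hemiacetal to the acidic para-formyl phenol.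

Step 6
Reactants: 9 phloroglucinol
Product: 10 2,4,6-trihydroxybenzene-1,3-dicarbaldehyde (diformylphloroglucinol)
Conditions: POCl3 (2.2 equiv), DMF (2.2 equiv), EtOAc, 0 → 25 °C; then H2O, 50 °C
Reagents that add atoms: N,N-dimethylformamide, CN(C)C=O; water, O
Why: Double Vilsmeier–Haack formylation (aromatic substitution by the chloroiminium ion, then hydrolysis) of the highly activated triol stops at the dialdehyde when two equivalents are used, since each formyl group deactivates the ring, and leaves exactly one nucleophilic ring carbon.

Step 7
Reactants: 8 (4S)-4-isobutyl-3-isopropyl-5,7-dimethoxy-4H-chromene-6-carbaldehyde; 10 2,4,6-trihydroxybenzene-1,3-dicarbaldehyde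
Product: 12 5-[(2R,3R,4S)-6-formyl-4-isobutyl-3-isopropyl-5,7-dimethoxychroman-2-yl]-2,4,6-trihydroxybenzene-1,3-dicarbaldehyde, via C3-protonated oxocarbenium ion 11 (not isolated)
Conditions: 10 (1.5 equiv), CF3SO3H (10 mol %), (CF3)2CHOH–CH2Cl2 1:2, −30 → 0 °C; 25 °C if C2 must be equilibrated
Reagents that add atoms: none
Why: Acid-catalysed hydroarylation of a cyclic enol ether, that is a Friedel–Crafts alkylation by a 2-oxocarbenium ion of the kind used to make aryl C-glycosides from glycals and phenols: in 8 the peri 5-methoxy and the 3-isopropyl group push the 4-isobutyl group pseudoaxial, so the proton should add to C3 on the opposite face (3,4-cis, 3R, cation 11) and the only unsubstituted ring carbon of 10 should then attack C2 on that same open face (2,3-trans, 2R), any O-aryl acetal reverting to 11 under the acid, while the 6-formyl group keeps C8 of ring A from competing, the low temperature disfavours hydride transfer from unreacted chromene, and reversible C2–O1 ionisation through the ortho-hydroxy ring B lets C2 settle in the arrangement with equatorial aryl and isopropyl and axial isobutyl.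

Step 8
Reactants: 12 5-[(2R,3R,4S)-6-formyl-4-isobutyl-3-isopropyl-5,7-dimethoxychroman-2-yl]-2,4,6-trihydroxybenzene-1,3-dicarbaldehyde
Product: 13 5-[(2R,3R,4S)-6-formyl-5,7-dihydroxy-4-isobutyl-3-isopropylchroman-2-yl]-2,4,6-trihydroxybenzene-1,3-dicarbaldehyde (target)
Conditions: BBr3 (8 equiv), CH2Cl2, −78 → 0 °C; then H2O
Reagents that add atoms: none
Why: Boron tribromide cleavage of aryl methyl ethers: boron bound between the C6 carbonyl and each flanking methoxy oxygen activates both methyl groups for bromide attack at low temperature (the tribromide is chosen because milder boron halides tend to stop after the first ortho ether), C3 and C4 carry no ionisable bond, and C2, should its benzylic C–O bond open reversibly, can only reclose through O1 to the preferred 2,3-trans isomer already present.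

Compound list
1 | isovaleraldehyde (3-methylbutanal) | CC(C)CC=O | starting material
2 | (E)-2-isopropyl-5-methylhex-2-enal | CC(C)C/C=C(/C=O)C(C)C | intermediate
3 | 4-hydroxy-2,6-dimethoxybenzaldehyde | COc1cc(O)cc(OC)c1C=O | starting material
4 | 4-(1,3-dithian-2-yl)-3,5-dimethoxyphenol | COc1cc(O)cc(OC)c1C1SCCCS1 | intermediate
5 | (3S)-3-[3-(1,3-dithian-2-yl)-6-hydroxy-2,4-dimethoxyphenyl]-2-isopropyl-5-methylhexanal (C2 epimers; formed in the flask) | CC(C)C[C@H](c1c(O)cc(OC)c(C2SCCCS2)c1OC)C(C=O)C(C)C | intermediate
6 | (4S)-6-(1,3-dithian-2-yl)-4-isobutyl-3-isopropyl-5,7-dimethoxychroman-2-ol (C2/C3 epimer mixture) | CC(C)C[C@@H]1c2c(cc(OC)c(C3SCCCS3)c2OC)OC(O)C1C(C)C | intermediate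
7 | (4S)-2-hydroxy-4-isobutyl-3-isopropyl-5,7-dimethoxychroman-6-carbaldehyde (C2/C3 epimer mixture) | CC(C)C[C@@H]1c2c(cc(OC)c(C=O)c2OC)OC(O)C1C(C)C | intermediate
8 | (4S)-4-isobutyl-3-isopropyl-5,7-dimethoxy-4H-chromene-6-carbaldehyde | CC(C)C[C@@H]1c2c(cc(OC)c(C=O)c2OC)OC=C1C(C)C | intermediate
9 | phloroglucinol (benzene-1,3,5-triol) | Oc1cc(O)cc(O)c1 | starting material
10 | 2,4,6-trihydroxybenzene-1,3-dicarbaldehyde (diformylphloroglucinol) | O=Cc1c(O)cc(O)c(C=O)c1O | intermediate
11 | (3R,4S)-6-formyl-4-isobutyl-3-isopropyl-5,7-dimethoxy-3,4-dihydrochromenylium ion (formed in the flask) | CC(C)C[C@@H]1c2c(cc(OC)c(C=O)c2OC)[O+]=C[C@@H]1C(C)C | intermediate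
12 | 5-[(2R,3R,4S)-6-formyl-4-isobutyl-3-isopropyl-5,7-dimethoxychroman-2-yl]-2,4,6-trihydroxybenzene-1,3-dicarbaldehyde | CC(C)C[C@@H]1c2c(cc(OC)c(C=O)c2OC)O[C@@H](c2c(O)c(C=O)c(O)c(C=O)c2O)[C@@H]1C(C)C | intermediate
13 | 5-[(2R,3R,4S)-6-formyl-5,7-dihydroxy-4-isobutyl-3-isopropylchroman-2-yl]-2,4,6-trihydroxybenzene-1,3-dicarbaldehyde | CC(C)C[C@@H]1c2c(cc(O)c(C=O)c2O)O[C@@H](c2c(O)c(C=O)c(O)c(C=O)c2O)[C@@H]1C(C)C | target

Total steps: 8. Longest linear sequence: 6 steps (1 → 2 → 6 → 7 → 8 → 12 → 13; the same count from 3).

Steps most likely to fail

1. Step 3 (the step that carries the label). The amine may condense too slowly with the hindered α-branched enal, so that an unselective acid-catalysed background alkylation takes over, or the two faces of the β-carbon may be poorly distinguished. The fallback uses known chemistry, sets out from 4 and 1 and returns at 6; it forms C3–C4 instead of C4–C4a. Phenol 4, aldehyde 1 and 4-MeC6H4SO2Na in HCO2H–H2O at 25 °C should condense (Mannich-type three-component α-sulfonylalkylation of an electron-rich phenol) to racemic 4-(1,3-dithian-2-yl)-3,5-dimethoxy-2-[3-methyl-1-(4-methylbenzenesulfonyl)butyl]phenol F1. With NaHCO3 in toluene–H2O, F1 should lose sulfinate to the ortho-quinone methide 4-(1,3-dithian-2-yl)-3,5-dimethoxy-6-(3-methylbutylidene)cyclohexa-2,4-dien-1-one F2. F2 is intercepted in the same flask by the enamine from a second equivalent of 1 and α,α-diphenylprolinol trimethylsilyl ether (20 mol %). This enamine-catalysed Michael addition of an aldehyde to an ortho-quinone methide generated in the flask is a known asymmetric reaction type. Hydrolysis gives aldehyde 5, which closes to lactol 6. Here the catalyst fixes C3 and C4 follows through the relative topicity, so the catalyst enantiomer is chosen for 4S. The minor 3,4-diastereomer, which carries the wrong C4, is removed by chromatography before step 5 erases C3.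

2. Step 7. The protonated enol ether may be consumed by hydride transfer from unreacted chromene or by hydration faster than the doubly formylated, weakly nucleophilic ring B attacks, and control of C2 may be incomplete. The fallback sets out from 8 and 9 and returns at 12; ring B enters as the much stronger nucleophile phloroglucinol and is formylated afterwards. Chromene 8 and an excess of 9 (5 equiv) with p-TsOH·H2O (10 mol %) in MeCN at 0 °C should give (2R,3R,4S)-4-isobutyl-3-isopropyl-5,7-dimethoxy-2-(2,4,6-trihydroxyphenyl)chroman-6-carbaldehyde F3 by the same protonation/Friedel–Crafts sequence, the excess of 9 suppressing double alkylation. Vilsmeier–Haack diformylation (POCl3, DMF, EtOAc; then H2O) of the two free positions of the trihydroxyphenyl ring then gives 12. Ring A is protected from formylation at C8 by its own formyl group.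

3. Step 8. The second ether cleavage may stall once the first phenol is locked in a boron chelate, and prolonged exposure to the Lewis acid may ionise the benzylic C2–O1 bond or degrade the polyformylated phenol. The fallback sets out from 8 and returns at 13; the methyl ethers are exchanged for acetates while the molecule is still a base-stable chromene, so that the last step is a mild ester cleavage. Chromene 8 with 4-MeC6H4SLi (6 equiv) in DMPU at 120 °C should give (4S)-5,7-dihydroxy-4-isobutyl-3-isopropyl-4H-chromene-6-carbaldehyde F4 by SN2 demethylation of the aryl methyl ethers, which the ortho formyl group activates. Ac2O, pyridine and DMAP (cat.) in CH2Cl2 at 0 °C then give (4S)-6-formyl-4-isobutyl-3-isopropyl-4H-chromene-5,7-diyl diacetate F5, whose ester groups deactivate C8 as the formyl group does. Hydroarylation with 10 under the conditions of step 7 gives (2R,3R,4S)-2-(3,5-diformyl-2,4,6-trihydroxyphenyl)-6-formyl-4-isobutyl-3-isopropylchroman-5,7-diyl diacetate F6. NaHCO3 in MeOH at 25 °C cleaves the two activated aryl acetates to 13.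

Further compounds
F1 | step 3 | 4-(1,3-dithian-2-yl)-3,5-dimethoxy-2-[3-methyl-1-(4-methylbenzenesulfonyl)butyl]phenol (racemic) | CC(C)CC(c1c(O)cc(OC)c(C2SCCCS2)c1OC)S(=O)(=O)c1ccc(C)cc1
F2 | step 3 | 4-(1,3-dithian-2-yl)-3,5-dimethoxy-6-(3-methylbutylidene)cyclohexa-2,4-dien-1-one | CC(C)CC=C1C(=O)C=C(OC)C(C2SCCCS2)=C1OC
F3 | step 7 | (2R,3R,4S)-4-isobutyl-3-isopropyl-5,7-dimethoxy-2-(2,4,6-trihydroxyphenyl)chroman-6-carbaldehyde | CC(C)C[C@@H]1c2c(cc(OC)c(C=O)c2OC)O[C@@H](c2c(O)cc(O)cc2O)[C@@H]1C(C)C
F4 | step 8 | (4S)-5,7-dihydroxy-4-isobutyl-3-isopropyl-4H-chromene-6-carbaldehyde | CC(C)C[C@@H]1c2c(cc(O)c(C=O)c2O)OC=C1C(C)C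
F5 | step 8 | (4S)-6-formyl-4-isobutyl-3-isopropyl-4H-chromene-5,7-diyl diacetate | CC(C)C[C@@H]1c2c(cc(OC(C)=O)c(C=O)c2OC(C)=O)OC=C1C(C)C
F6 | step 8 | (2R,3R,4S)-2-(3,5-diformyl-2,4,6-trihydroxyphenyl)-6-formyl-4-isobutyl-3-isopropylchroman-5,7-diyl diacetate | CC(C)C[C@@H]1c2c(cc(OC(C)=O)c(C=O)c2OC(C)=O)O[C@@H](c2c(O)c(C=O)c(O)c(C=O)c2O)[C@@H]1C(C)C
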